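**Retrosynthetic overview**
1. Target 27 ⇒ diol 24 (both Z-angelates are put on last) ⇒ acetonide 23 of the tricyclic enone.
2. 23 ⇒ cyclobutenone 20. C1–C11 and C4–C5 are made together when Rh cuts the temporary C1–C4 bond of the four-membered ketone and sews the C5=C11 alkene of the cycloheptene into it (a formal vinylketene + alkene [4+2]).
3. Enabling feature: the cyclohexenone ring C1(=O)–C2=C3(CH3)–C4–C5–C11 is a four-carbon vinylketene unit laid across the C5–C11 edge of the seven-membered ring C5–C6–C7–C8–C9–C10–C11. C4 and C11 both hang on quaternary C10 (a one-atom tether), and the alkene lies between quaternary C6 and C10, so no β- or allylic hydrogen can divert the metal.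
4. 20 ⇐ acid 14 (aldoketene + ethoxyacetylene [2+2], then MeLi/H3O+). C10 ⇐ Ireland–Claisen from the CBS-set C5 carbinol. C6/C7 ⇐ ketoreductase desymmetrisation of the prochiral dione 3.
5. Ring order: cycloheptane (bought) → dioxane (protecting ring) → cyclobutenone (temporary) → six-membered ring and cyclobutane together in the key step.

Key step: step 12

Remark: locants follow the longipinane skeleton and are used for the same atoms in every intermediate. C1 = enone C=O, C2 = enone CH, C3 = C–CH3, C4 and C11 = cyclobutane CH next to C3 and C1, C5 = cyclobutane CH next to C6, C6 = C(CH3)(CH2O), C7 = CH–O, C8/C9 = CH2, C10 = cyclobutane C–CH3.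
Assumption: a commercial ketoreductase panel contains a variant that gives the (2R,3S) isomer 4.

Step 1
Reactants: 1 cycloheptane-1,3-dione
Product: 2 2-methylcycloheptane-1,3-dione
Conditions: MeI, K2CO3, acetone, reflux
Reagents that add atoms: iodomethane, CI
Why: Classical C-alkylation of the stabilised 1,3-diketone enolate with a soft electrophile; no stereocentre is formed.

Step 2
Reactants: 2 2-methylcycloheptane-1,3-dione
Product: 3 2-(hydroxymethyl)-2-methylcycloheptane-1,3-dione
Conditions: 37% aq. CH2O, Et3N (cat.), THF, 0 °C → rt
Reagents that add atoms: formaldehyde, C=O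
Why: Base-catalysed aldol hydroxymethylation of the tertiary β-diketone carbon installs the future quaternary C6; the product keeps a mirror plane through C6 and is achiral.

Step 3
Reactants: 3 2-(hydroxymethyl)-2-methylcycloheptane-1,3-dione
Product: 4 (2R,3S)-3-hydroxy-2-(hydroxymethyl)-2-methylcycloheptan-1-one (ring OH trans to the CH2OH arm)
Conditions: ketoreductase (NADPH-dependent KRED), NADP+ (cat.), i-PrOH, phosphate buffer pH 7, 30 °C
Reagents that add atoms: none
Why: In this enzymatic desymmetrisation of a prochiral 2,2-disubstituted 1,3-diketone (ketoreductase class), the active site reduces one enantiotopic carbonyl from one face, which sets C7 (S) and thereby makes C6 stereogenic (R).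

Step 4
Reactants: 4 (2R,3S)-3-hydroxy-2-(hydroxymethyl)-2-methylcycloheptan-1-one
Product: 5 acetonide ketone (trans-fused 2,2-dimethyl-1,3-dioxane across C6/C7; C5 ketone)
Conditions: 2,2-dimethoxypropane, PPTS (cat.), CH2Cl2, rt
Reagents that add atoms: 2,2-dimethoxypropane, COC(C)(C)OC
Why: Acid-catalysed transacetalisation ties the 1,3-diol into one six-membered ring, which blocks both retro-aldol pathways; no stereocentre is touched.

Step 5
Reactants: 5 acetonide ketone
Product: 7 acetonide enone (C5 ketone conjugated to C11=C10), via lithium enolate 6 (not isolated)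
Conditions: LDA, THF, −78 °C; then PhS(Cl)=N-t-Bu, −78 °C
Reagents that add atoms: none
Why: This is a one-pot enolate dehydrogenation (S-transfer, then syn-elimination), and since C6 is quaternary the ketone can only enolise towards C11, so the regiochemistry is fixed.

Step 6
Reactants: 7 acetonide enone
Product: 9 acetonide β-methyl enone (CH3 on C10), via lithium enolate 8 (not isolated)
Conditions: MeLi (2 equiv), CuI, Et2O, −78 → −20 °C; then PhS(Cl)=N-t-Bu, −78 °C
Reagents that add atoms: lithium dimethylcuprate, [Li+].C[Cu-]C
Why: Cuprate 1,4-addition followed by in-situ dehydrogenation of the regiodefined enolate (one-pot β-alkylation of an enone); the transient C10 stereocentre is erased again.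

Step 7
Reactants: 9 acetonide β-methyl enone
Product: 10 (5S)-allylic alcohol (C5–OH cis to the C6–CH2O arm)
Conditions: (R)-Me-CBS (15 mol %), BH3·SMe2, THF, −30 °C; MeOH
Reagents that add atoms: none
Why: In this CBS reduction the oxazaborolidine reads quaternary C6 as the large and the =CH (C11) as the small carbonyl substituent, so the (R)-catalyst should deliver hydride to the face that gives the (5S)-carbinol under reagent control.

Step 8
Reactants: 10 (5S)-allylic alcohol
Product: 11 (5S)-allylic acetate
Conditions: Ac2O, pyridine, DMAP (cat.), CH2Cl2, rt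
Reagents that add atoms: acetic anhydride, CC(=O)OC(C)=O
Why: DMAP-catalysed O-acylation occurs at oxygen only, so C5 keeps its configuration.

Step 9
Reactants: 11 (5S)-allylic acetate
Product: 14 (10R)-cycloheptenylacetic acid (CH2CO2H on C10 cis to the C6–CH2O arm; cis C5=C11 alkene), via silyl ketene acetal 12 (not isolated), via trimethylsilyl ester 13 (not isolated)
Conditions: LDA, TMSCl, THF, −78 °C → reflux; then aq. citric acid
Reagents that add atoms: none
Why: The suprafacial [3,3] shift of the Ireland–Claisen rearrangement trades the C5–O bond for a C10–C bond on the same ring face (1,3-chirality transfer), which sets quaternary C10 and places the alkene between C6 and C10.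

Step 10
Reactants: 14 (10R)-cycloheptenylacetic acid; 15 ethoxyacetylene
Product: 18 3-ethoxy-4-substituted cyclobut-2-enone (both epimers at the ring CH), via acid chloride 16 (not isolated), via aldoketene 17 (not isolated)
Conditions: 1-chloro-N,N,2-trimethylpropenylamine, CH2Cl2, 0 °C; then 15 (5 equiv), Et3N, 0 → 40 °C
Reagents that add atoms: none
Why: In the ketene–ynol ether [2+2] the ketene carbonyl carbon bonds to the nucleophilic CH of the ynol ether, and the one-atom distance to the ring alkene rules out an intramolecular [2+2]; the new ring CH is formed as a mixture that converges later.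

Step 11
Reactants: 18 3-ethoxy-4-substituted cyclobut-2-enone
Product: 20 3-methyl-4-substituted cyclobut-2-enone (ring C1–C2–C3–C4 with C4 on C10; both C4 epimers), via tertiary cyclobutenol 19 (not isolated)
Conditions: MeLi, Et2O, −78 °C; then 1 M HCl, THF, 0 °C, short contact
Reagents that add atoms: methyllithium, [Li]C; water, O
Why: 1,2-Addition to the vinylogous ester followed by acid-induced carbonyl transposition (Stork–Danheiser type) places CH3 on C3 and the carbonyl on C1; the ethoxy-stabilised cation forms fast enough for the acetonide to survive.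

Step 12
Reactants: 20 3-methyl-4-substituted cyclobut-2-enone
Product: 23 tricyclic enone acetonide, via rhodacyclopentenone 21 (not isolated), via rhodabicyclooctenone 22 (not isolated)
Conditions: [Rh(C2H4)2Cl]2 (5 mol %), P[3,5-(CF3)2C6H3]3 (20 mol %), CO (1 atm), 1,4-dioxane, 120 °C
Reagents that add atoms: none
Why: Proposed new method: Rh(I) adds oxidatively into the strained acyl–C(sp3) bond C1–C4 to give rhodacyclopentenone 21 (the two C4 epimers of 20 interconvert at 120 °C by reversible 4π ring opening and η1/η3 slippage, so both feed the one productive diastereomer), the C5=C11 alkene held next to Rh by C10 inserts into the Rh–acyl bond, and C(sp3)–C(allyl) reductive elimination from 22 releases 23. The closest known reaction types are the Rh-catalysed "cut-and-sew" carboacylation of tethered alkenes by cyclobutanones and benzocyclobutenones, the Rh-catalysed [4+2] of cyclobutenones with strained alkenes, and cyclobutane-forming reductive elimination from five-membered nickela- and ferracycles; new here are the one-atom tether and the four-membered ring made in the last event. Ring closure 1 (C1–C11) is a 6-exo-trig migratory insertion that makes the carbocycle C1–C2–C3–C4–C10–C11, and ring closure 2 (C4–C5) is the contraction of the five-membered rhodacycle Rh–C4–C10–C11–C5 to the cyclobutane, which at the same time completes the cyclohexenone C1–C2–C3–C4–C5–C11. C10 is the only controller: its side arm can reach only the alkene face on its own side, the insertion is syn and both Rh–C bonds are replaced with retention, so C11, C5 and C4 follow from C10. The step needs coupling at C4 (γ) rather than C2 (α) and insertion rather than CO loss: closure at C2 would give a strained β,γ-unsaturated cyclobutanone that Rh can re-open, whereas the conjugated enone 23 has no four-membered acyl ring left and is the sink, the π-acidic phosphine should speed reductive elimination, and 1 atm CO should hold back decarbonylation. The alkyl–Rh carbon C5 lies between quaternary C6 and C11, whose H is anti to Rh, so β-hydride elimination, alkene migration and ene pathways have no hydrogen to use.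

Step 13
Reactants: 23 tricyclic enone acetonide
Product: 24 tricyclic enone diol (C7–OH and C6–CH2OH)
Conditions: AcOH–H2O 4:1, 40 °C
Reagents that add atoms: none
Why: Mild acetal hydrolysis is tolerated by the verbenone-type enone and cyclobutane, and C4 and C11 are bridgeheads that cannot enolise, so no stereocentre is at risk.

Step 14
Reactants: 24 tricyclic enone diol; 25 angelic acid ((Z)-2-methylbut-2-enoic acid)
Product: 27 target bis-angelate CNP0240716.1, via mixed anhydride 26 (not isolated)
Conditions: 25 (6 equiv), 2,4,6-Cl3C6H2COCl, Et3N, toluene, rt; then 24, 80 °C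
Reagents that add atoms: none
Why: Yamaguchi-type mixed-anhydride acylation without a nucleophilic catalyst avoids the addition–elimination channel that turns angelate into tiglate, so both Z-alkenes come unchanged from 25.

**Compound list**
1 | cycloheptane-1,3-dione | O=C1CCCCC(=O)C1 | starting material
2 | 2-methylcycloheptane-1,3-dione | CC1C(=O)CCCCC1=O | intermediate
3 | 2-(hydroxymethyl)-2-methylcycloheptane-1,3-dione | OCC1(C)C(=O)CCCCC1=O | intermediate
4 | (2R,3S)-3-hydroxy-2-(hydroxymethyl)-2-methylcycloheptan-1-one | OC[C@@]1(C)C(=O)CCCC[C@@H]1O | intermediate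
5 | acetonide ketone | O1C[C@@]2(C)C(=O)CCCC[C@@H]2OC1(C)C | intermediate
6 | lithium enolate of 5 (not isolated) | O1C[C@@]2(C)C(O[Li])=CCCC[C@@H]2OC1(C)C | intermediate
7 | acetonide enone | O1C[C@@]2(C)C(=O)C=CCC[C@@H]2OC1(C)C | intermediate
8 | lithium enolate after methyl addition (not isolated) | O1C[C@@]2(C)C(O[Li])=CC(C)CC[C@@H]2OC1(C)C | intermediate
9 | acetonide β-methyl enone | O1C[C@@]2(C)C(=O)C=C(C)CC[C@@H]2OC1(C)C | intermediate
10 | (5S)-allylic alcohol | O1C[C@@]2(C)[C@@H](O)C=C(C)CC[C@@H]2OC1(C)C | intermediate
11 | (5S)-allylic acetate | O1C[C@@]2(C)[C@@H](OC(C)=O)C=C(C)CC[C@@H]2OC1(C)C | intermediate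
12 | silyl ketene acetal (not isolated) | O1C[C@@]2(C)[C@@H](OC(=C)O[Si](C)(C)C)C=C(C)CC[C@@H]2OC1(C)C | intermediate
13 | trimethylsilyl ester (not isolated) | O1C[C@@]2(C)C=C[C@@](C)(CC(=O)O[Si](C)(C)C)CC[C@@H]2OC1(C)C | intermediate
14 | (10R)-cycloheptenylacetic acid | O1C[C@@]2(C)C=C[C@@](C)(CC(=O)O)CC[C@@H]2OC1(C)C | intermediate
15 | ethoxyacetylene | CCOC#C | starting material
16 | acid chloride (not isolated) | O1C[C@@]2(C)C=C[C@@](C)(CC(=O)Cl)CC[C@@H]2OC1(C)C | intermediate
17 | aldoketene (not isolated) | O1C[C@@]2(C)C=C[C@@](C)(C=C=O)CC[C@@H]2OC1(C)C | intermediate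
18 | 3-ethoxy-4-substituted cyclobut-2-enone (ring CH epimers) | O1C[C@@]2(C)C=C[C@@](C)(C3C(=O)C=C3OCC)CC[C@@H]2OC1(C)C | intermediate
19 | tertiary cyclobutenol (not isolated) | O1C[C@@]2(C)C=C[C@@](C)(C3C(C)(O)C=C3OCC)CC[C@@H]2OC1(C)C | intermediate
20 | 3-methyl-4-substituted cyclobut-2-enone (C4 epimers) | O1C[C@@]2(C)C=C[C@@](C)(C3C(C)=CC3=O)CC[C@@H]2OC1(C)C | intermediate
21 | rhodacyclopentenone, ligands omitted (not isolated) | O1C[C@@]2(C)C=C[C@@](C)(C3[Rh]C(=O)C=C3C)CC[C@@H]2OC1(C)C | intermediate
22 | rhodabicyclooctenone, ligands omitted (not isolated) | O1C[C@@]2(C)[C@H]3[Rh][C@@H]4C(C)=CC(=O)[C@H]3[C@]4(C)CC[C@@H]2OC1(C)C | intermediate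
23 | tricyclic enone acetonide | O1C[C@@]2(C)[C@@H]3[C@H]4C(=O)C=C(C)[C@@H]3[C@@]4(C)CC[C@@H]2OC1(C)C | intermediate
24 | tricyclic enone diol | OC[C@@]1(C)[C@@H]2[C@H]3C(=O)C=C(C)[C@@H]2[C@@]3(C)CC[C@@H]1O | intermediate
25 | angelic acid | C/C=C(/C)C(=O)O | starting material
26 | angelic 2,4,6-trichlorobenzoic mixed anhydride (not isolated) | C/C=C(/C)C(=O)OC(=O)c1c(Cl)cc(Cl)cc1Cl | intermediate
27 | CNP0240716.1 | C/C=C(/C)C(=O)OC[C@@]1(C)[C@@H]2[C@H]3C(=O)C=C(C)[C@@H]2[C@@]3(C)CC[C@@H]1OC(=O)/C(C)=C\C | target

**Total step count:** 14. **Longest linear sequence:** 14 (from 1).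

**Steps most likely to fail**

Step 12 (proposed new method). Reductive elimination from the five-membered rhodacycle to a cyclobutane may be slower than decarbonylation, than closure at C2, or than release of the free vinylketene, which would react on by [2+2] or dimerisation.

The fallback sets out from 9, returns at 23 and uses only known reaction types. The cyclobutane is closed last by the classical intramolecular enolate alkylation. This needs the pseudo-symmetric assignment of atoms: the ring alkene becomes C4=C5 and the side arm becomes C11–C1.
- Enone 9 is reduced with (S)-Me-CBS/BH3 to the C5-epimeric allylic alcohol F1.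
- Eschenmoser–Claisen rearrangement (MeC(OMe)2NMe2, xylene, 140 °C) moves the chirality to C10 on the opposite ring face and gives the dimethylamide F2.
- 1-Propynyllithium/BF3·OEt2 converts it into the ynone F3, and NaI/AcOH adds HI to give the (Z)-β-iodoenone F4.
- Iodine-atom-transfer radical cyclisation ((Bu3Sn)2 cat., hν, benzene) closes C3–C4 in the 6-exo mode and should deliver iodine to the convex face of C5, giving the bicyclic iodo enone F5.
- KHMDS (THF, −78 → 0 °C) forms the cross-conjugated C11 enolate, which displaces the iodide with inversion (C5–C11) to give 23.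

Step 3. The enzyme may discriminate poorly between the enantiotopic carbonyls or the two faces, and retro-aldol loss of formaldehyde may compete in the buffer.

The fallback sets out from 3 and returns at 4. In an Evans–Saksena reduction (Me4NBH(OAc)3, MeCN–AcOH, −20 °C) the boron bound to the CH2OH group delivers hydride to the carbonyl face on its own side. This fixes the trans relationship but gives the racemate, that is 4 together with its enantiomer F6. A lipase (vinyl acetate, MTBE) chosen to acetylate the primary OH of the antipode turns it into the monoacetate F7. Unreacted 4 is separated and rejoins the route at step 4.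

Step 14. The angeloyl unit may isomerise from Z to E during the long heating, and acylation of the neopentyl secondary C7–OH may stay incomplete.

The fallback sets out from 24 and returns at 27. DCC/DMAP esterification with the small, non-isomerisable 2-[bis(2,2,2-trifluoroethoxy)phosphoryl]propanoic acid gives the bis(phosphonopropionate) F8. A double Still–Gennari olefination (KHMDS, 18-crown-6, THF, −78 °C, acetaldehyde) then builds both Z-trisubstituted alkenes on the esters already in place and gives 27.

**Further compounds**
F1 | step 12 | C5-epimeric allylic alcohol | O1C[C@@]2(C)[C@H](O)C=C(C)CC[C@@H]2OC1(C)C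
F2 | step 12 | C10-epimeric cycloheptenyl-N,N-dimethylacetamide | O1C[C@@]2(C)C=C[C@](C)(CC(=O)N(C)C)CC[C@@H]2OC1(C)C
F3 | step 12 | ynone | O1C[C@@]2(C)C=C[C@](C)(CC(=O)C#CC)CC[C@@H]2OC1(C)C
F4 | step 12 | (Z)-β-iodoenone | O1C[C@@]2(C)C=C[C@](C)(CC(=O)/C=C(/C)I)CC[C@@H]2OC1(C)C
F5 | step 12 | bicyclic iodo enone | O1C[C@@]2(C)[C@@H](I)[C@@H]3C(C)=CC(=O)C[C@]3(C)CC[C@@H]2OC1(C)C
F6 | step 3 | enantiomer of 4 | OC[C@]1(C)C(=O)CCCC[C@H]1O
F7 | step 3 | primary monoacetate of F6 | CC(=O)OC[C@]1(C)C(=O)CCCC[C@H]1O
F8 | step 14 | bis(phosphonopropionate) of 24 | CC(P(=O)(OCC(F)(F)F)OCC(F)(F)F)C(=O)OC[C@@]1(C)[C@@H]2[C@H]3C(=O)C=C(C)[C@@H]2[C@@]3(C)CC[C@@H]1OC(=O)C(C)P(=O)(OCC(F)(F)F)OCC(F)(F)F
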